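**Strategy.** The benzo ring of the indole is disconnected into three alkynes. C5 and C6, which carry the vicinal bromines, come from one symmetric alkyne; C4/C3a and C7/C7a come from a diyne whose two alkynes are linked through N1–C2–C3. A cobalt-mediated [2+2+2] cocyclisation of bis(trimethylsilyl)acetylene with an N-tosyl ynamide diyne (N-ethynyl-N-but-3-ynyl sulfonamide) forms C3a–C7a, C4–C5 and C6–C7 in one operation. It closes the benzene ring and the five-membered nitrogen ring as an indoline with silicon at exactly C5 and C6. Ipso-bromination, aromatisation, N-methylation, Mannich aminomethylation, C2 bromination and N-oxidation finish the target.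

Key step: step 3

Remarks on the chemistry:
- The target has no stereocentre (the N-oxide nitrogen carries two methyl groups), so it is achiral and no stereocontrol is needed.
- Atom map of the key step: the ynamide carbons become C7a and C7, the butynyl alkyne carbons become C3a and C4, and the silylalkyne carbons become C5 and C6. The three-atom N1–C2–C3 link between the alkynes makes the nitrogen ring five-membered.
- Phenyl[(trimethylsilyl)ethynyl]iodonium triflate is taken as a purchasable reagent.
- Amide and ammonium salts that exist in the flask before the next reagent or the basic work-up are numbered as non-isolated intermediates.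

**Route**

Step 1
Reactants: 1 but-3-yn-1-amine; 2 4-toluenesulfonyl chloride
Product: 3 N-(but-3-yn-1-yl)-4-methylbenzenesulfonamide
Conditions: TsCl (1.05 equiv), Et3N (1.5 equiv), CH2Cl2, 0 °C → rt
Reagents that add atoms: 4-toluenesulfonyl chloride (2), Cc1ccc(cc1)S(Cl)(=O)=O
Why: N-sulfonylation of a primary amine; the terminal alkyne is inert to sulfonyl chloride and triethylamine.

Step 2
Reactants: 3 N-(but-3-yn-1-yl)-4-methylbenzenesulfonamide; 4 phenyl[(trimethylsilyl)ethynyl]iodonium trifluoromethanesulfonate
Product: 7 N-(but-3-yn-1-yl)-N-ethynyl-4-methylbenzenesulfonamide, via potassium sulfonamide salt 5 (not isolated), via silyl-capped ynamide 6 (not isolated)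
Conditions: KHMDS (1.0 equiv), PhMe, 0 °C; 4 (1.05 equiv), 0 °C → rt; then TBAF (1.2 equiv, wet THF), 0 °C
Reagents that add atoms: phenyl[(trimethylsilyl)ethynyl]iodonium triflate (4), C[Si](C)(C)C#C[I+]c1ccccc1.[O-]S(=O)(=O)C(F)(F)F
Why: N-alkynylation of a sulfonamide anion with an alkynyl(aryl)iodonium salt (addition at the β-carbon, loss of iodobenzene, 1,2-silyl shift of the alkylidene carbene), then fluoride C–Si cleavage in the same flask; one equivalent of base removes only the far more acidic N–H, and the sensitive terminal ynamide is unmasked last, directly before use.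

Step 3
Reactants: 7 N-(but-3-yn-1-yl)-N-ethynyl-4-methylbenzenesulfonamide; 8 bis(trimethylsilyl)acetylene
Product: 9 1-[(4-methylphenyl)sulfonyl]-5,6-bis(trimethylsilyl)indoline
Conditions: CpCo(CO)2 (10 mol %), 8 as solvent (large excess, recovered by distillation), hν (visible lamp), reflux (ca. 135 °C); 7 added by syringe pump over ca. 10 h
Reagents that add atoms: bis(trimethylsilyl)acetylene (8), C[Si](C)(C)C#C[Si](C)(C)C
Why: Loss of CO from CpCo(CO)2 under light and heat frees a CpCo fragment that binds both alkynes of 7 and couples them oxidatively to a bicyclic cobaltacyclopentadiene, forming C3a–C7a; 8 then inserts into a Co–C bond (or adds in a [4+2] sense) and reductive elimination forms C4–C5 and C6–C7 and releases the arene. The closest known reaction type is the CpCo-mediated [2+2+2] cocyclisation of α,ω-diynes with bis(trimethylsilyl)acetylene, together with the transition-metal cyclotrimerisation of sulfonyl ynamide diynes to indolines. The five-membered nitrogen ring closes first, by intramolecular alkyne–alkyne coupling across the three-atom N1–C2–C3 link during metallacycle formation; the benzene ring closes second, by intermolecular incorporation of the third alkyne into the metallacycle. No stereocentre is created. The step needs chemoselectivity for cross- over self-cyclotrimerisation: 8 is too hindered to trimerise and serves as solvent, while slow addition keeps 7 dilute so that the cobaltacycle meets 8 before a second diyne. Regiochemistry cannot go wrong because 8 is symmetric, and the tosyl group both stabilises the ynamide and keeps nitrogen from binding cobalt.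

Step 4
Reactants: 9 1-[(4-methylphenyl)sulfonyl]-5,6-bis(trimethylsilyl)indoline
Product: 10 5,6-dibromo-1-[(4-methylphenyl)sulfonyl]indoline
Conditions: Br2 (2.4 equiv), pyridine (0.2 equiv), CH2Cl2, 0 °C → rt, dark; aq. Na2S2O3
Reagents that add atoms: bromine, BrBr
Why: Electrophilic ipso-bromodesilylation of an aryl silane: the β-silicon effect steers bromine to the two silylated carbons, relief of strain between the vicinal SiMe3 groups speeds the first exchange, and the sulfonamide keeps C7 deactivated.

Step 5
Reactants: 10 5,6-dibromo-1-[(4-methylphenyl)sulfonyl]indoline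
Product: 12 5,6-dibromoindoline, via indolinium triflate 11 (not isolated)
Conditions: TfOH (3 equiv), ClCH2CH2Cl, 80 °C; then aq. NaOH
Reagents that add atoms: none
Why: Acid hydrolysis of an N-aryl sulfonamide (N-protonation and S–N cleavage, the tosyl group ending as the sulfonic acid after aqueous work-up), chosen because aryl bromides are inert to acid but not to dissolving-metal or Mg/MeOH detosylation.

Step 6
Reactants: 12 5,6-dibromoindoline
Product: 13 5,6-dibromo-1H-indole
Conditions: activated MnO2 (10 equiv), CH2Cl2, rt → reflux
Reagents that add atoms: none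
Why: Dehydrogenation of an N–H indoline to the indole with activated manganese dioxide, driven by aromatisation and harmless to C–Br bonds.

Step 7
Reactants: 13 5,6-dibromo-1H-indole
Product: 14 5,6-dibromo-1-methyl-1H-indole
Conditions: MeI (1.5 equiv), Cs2CO3 (2 equiv), DMF, rt
Reagents that add atoms: iodomethane, CI
Why: N-alkylation of an indole (SN2 on methyl iodide) under carbonate base, the N–H being the only acidic site and made more acidic by the two bromines.

Step 8
Reactants: 14 5,6-dibromo-1-methyl-1H-indole
Product: 16 1-(5,6-dibromo-1-methyl-1H-indol-3-yl)-N,N-dimethylmethanamine, via dibromogramine hydroiodide 15 (not isolated)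
Conditions: Me2N+=CH2 I− (1.2 equiv), MeCN, rt → 50 °C; then aq. NaOH
Reagents that add atoms: N,N-dimethylmethyleneiminium iodide, C=[N+](C)C.[I-]
Why: Mannich reaction with a preformed iminium salt, an electrophilic substitution at C3, the most nucleophilic position of an N-alkylindole.

Step 9
Reactants: 16 1-(5,6-dibromo-1-methyl-1H-indol-3-yl)-N,N-dimethylmethanamine
Product: 19 1-(2,5,6-tribromo-1-methyl-1H-indol-3-yl)-N,N-dimethylmethanamine, via dibromogramine trifluoroacetate 17 (not isolated), via tribromogramine trifluoroacetate 18 (not isolated)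
Conditions: TFA (2 equiv), CH2Cl2, 0 °C; NBS (1.05 equiv), 0 °C → rt, dark; then aq. NaOH
Reagents that add atoms: N-bromosuccinimide, O=C1CCC(=O)N1Br
Why: Electrophilic C2 bromination of a 3-substituted indole with NBS (attack at C3, 1,2-bromine shift, loss of H+), run on the ammonium salt so that the nitrogen lone pair can neither be oxidised nor expel the side chain by retro-Mannich fragmentation; the dibrominated benzo ring is too deactivated to compete.

Step 10
Reactants: 19 1-(2,5,6-tribromo-1-methyl-1H-indol-3-yl)-N,N-dimethylmethanamine
Product: 20 1-(2,5,6-tribromo-1-methyl-1H-indol-3-yl)-N,N-dimethylmethanamine N-oxide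
Conditions: mCPBA (1.0 equiv), CH2Cl2, 0 °C; filtration through basic alumina
Reagents that add atoms: 3-chloroperoxybenzoic acid, OOC(=O)c1cccc(Cl)c1
Why: Peracid oxidation of a tertiary amine to its N-oxide, which at 0 °C with one equivalent should be much faster than attack on the electron-poor 2-bromoindole π-system; the nitrogen bears two methyl groups and is not a stereocentre.

**Compound list**

1 | but-3-yn-1-amine | NCCC#C | starting material
2 | 4-toluenesulfonyl chloride | Cc1ccc(cc1)S(Cl)(=O)=O | starting material
3 | N-(but-3-yn-1-yl)-4-methylbenzenesulfonamide | Cc1ccc(cc1)S(=O)(=O)NCCC#C | intermediate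
4 | phenyl[(trimethylsilyl)ethynyl]iodonium trifluoromethanesulfonate | C[Si](C)(C)C#C[I+]c1ccccc1.[O-]S(=O)(=O)C(F)(F)F | starting material
5 | potassium salt of N-(but-3-yn-1-yl)-4-methylbenzenesulfonamide | Cc1ccc(cc1)S(=O)(=O)[N-]CCC#C.[K+] | intermediate (not isolated)
6 | N-(but-3-yn-1-yl)-4-methyl-N-[(trimethylsilyl)ethynyl]benzenesulfonamide | Cc1ccc(cc1)S(=O)(=O)N(CCC#C)C#C[Si](C)(C)C | intermediate (not isolated)
7 | N-(but-3-yn-1-yl)-N-ethynyl-4-methylbenzenesulfonamide | Cc1ccc(cc1)S(=O)(=O)N(C#C)CCC#C | intermediate
8 | bis(trimethylsilyl)acetylene | C[Si](C)(C)C#C[Si](C)(C)C | starting material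
9 | 1-[(4-methylphenyl)sulfonyl]-5,6-bis(trimethylsilyl)indoline | Cc1ccc(cc1)S(=O)(=O)N1CCc2cc([Si](C)(C)C)c([Si](C)(C)C)cc21 | intermediate
10 | 5,6-dibromo-1-[(4-methylphenyl)sulfonyl]indoline | Cc1ccc(cc1)S(=O)(=O)N1CCc2cc(Br)c(Br)cc21 | intermediate
11 | 5,6-dibromoindolinium trifluoromethanesulfonate | Brc1cc2CC[NH2+]c2cc1Br.[O-]S(=O)(=O)C(F)(F)F | intermediate (not isolated)
12 | 5,6-dibromoindoline | Brc1cc2CCNc2cc1Br | intermediate
13 | 5,6-dibromo-1H-indole | Brc1cc2cc[nH]c2cc1Br | intermediate
14 | 5,6-dibromo-1-methyl-1H-indole | Cn1ccc2cc(Br)c(Br)cc21 | intermediate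
15 | (5,6-dibromo-1-methyl-1H-indol-3-yl)methyl-dimethylammonium iodide | Cn1cc(C[NH+](C)C)c2cc(Br)c(Br)cc21.[I-] | intermediate (not isolated)
16 | 1-(5,6-dibromo-1-methyl-1H-indol-3-yl)-N,N-dimethylmethanamine | Cn1cc(CN(C)C)c2cc(Br)c(Br)cc21 | intermediate
17 | (5,6-dibromo-1-methyl-1H-indol-3-yl)methyl-dimethylammonium trifluoroacetate | Cn1cc(C[NH+](C)C)c2cc(Br)c(Br)cc21.[O-]C(=O)C(F)(F)F | intermediate (not isolated)
18 | (2,5,6-tribromo-1-methyl-1H-indol-3-yl)methyl-dimethylammonium trifluoroacetate | Cn1c(Br)c(C[NH+](C)C)c2cc(Br)c(Br)cc21.[O-]C(=O)C(F)(F)F | intermediate (not isolated)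
19 | 1-(2,5,6-tribromo-1-methyl-1H-indol-3-yl)-N,N-dimethylmethanamine | Cn1c(Br)c(CN(C)C)c2cc(Br)c(Br)cc21 | intermediate
20 | 1-(2,5,6-tribromo-1-methyl-1H-indol-3-yl)-N,N-dimethylmethanamine N-oxide | Cn1c(Br)c(C[N+](C)(C)[O-])c2cc(Br)c(Br)cc21 | target

**Step count**

Total steps: 10. Longest linear sequence: 10 steps (1 → 20).

**Three steps most likely to fail**

1. Step 3. Capture of the cobaltacycle by a second diyne molecule, or thermal and photochemical breakdown of the terminal ynamide, may outrun insertion of the hindered silylalkyne, so that oligomers form in place of the cross-product. Fallback: setting out from diyne 7, the cocyclisation would be moved to a catalyst that works near room temperature (cationic Rh(I)/BINAP in ClCH2CH2Cl). The two-carbon partner would be 1,2-bis(4,4,5,5-tetramethyl-1,3,2-dioxaborolan-2-yl)ethyne, a flatter and more electrophilic alkyne of a class established in diyne cyclotrimerisations. This should give 1-[(4-methylphenyl)sulfonyl]-5,6-bis(4,4,5,5-tetramethyl-1,3,2-dioxaborolan-2-yl)indoline F1. Copper(II) bromide in aqueous methanol at 80 °C (bromodeboronation) would then convert both C–B bonds into C–Br and rejoin the route at 10, so boron replaces silicon as placeholder and step 4 is no longer needed.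

2. Step 9. Bromine may attack C3 in an ipso sense and the aminomethyl arm may then be lost (retro-Mannich), or the amine may be oxidised if protonation is incomplete. Fallback: setting out from 14, the C2 bromine and the C3 carbon would be installed together through the oxindole. N-Chlorosuccinimide in CH2Cl2 should give 5,6-dibromo-3-chloro-1-methyl-1H-indole F2. Hot 85 % phosphoric acid in 2-methoxyethanol would hydrolyse it to 5,6-dibromo-1-methylindolin-2-one F3. POBr3/DMF (Vilsmeier–Haack haloformylation) would convert the lactam into 2,5,6-tribromo-1-methyl-1H-indole-3-carbaldehyde F4. Reductive amination with dimethylamine and NaBH(OAc)3 in ClCH2CH2Cl would then give 19, where the route is rejoined; steps 8 and 9 are bypassed.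

3. Step 5. Under strong acid the sulfonyl group may migrate to C7 instead of leaving, or S–N cleavage may stall. Fallback: setting out from 10, the ring would be aromatised before the sulfonyl group is removed, because an N-sulfonyl indole is cleaved by mild nucleophiles. Wohl–Ziegler bromination at benzylic C3 (NBS, AIBN, PhCF3, reflux) should give racemic 3,5,6-tribromo-1-[(4-methylphenyl)sulfonyl]indoline F5. DBU would remove HBr to give 5,6-dibromo-1-[(4-methylphenyl)sulfonyl]-1H-indole F6. Cs2CO3 in THF/MeOH would then cleave the N–S bond and rejoin the route at 13. Radical bromination at the tosyl methyl group would be harmless, since that group is discarded.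

**Further compounds**

F1 | step 3 | 1-[(4-methylphenyl)sulfonyl]-5,6-bis(4,4,5,5-tetramethyl-1,3,2-dioxaborolan-2-yl)indoline | Cc1ccc(cc1)S(=O)(=O)N1CCc2cc(B3OC(C)(C)C(C)(C)O3)c(B3OC(C)(C)C(C)(C)O3)cc21
F2 | step 9 | 5,6-dibromo-3-chloro-1-methyl-1H-indole | Cn1cc(Cl)c2cc(Br)c(Br)cc21
F3 | step 9 | 5,6-dibromo-1-methylindolin-2-one | CN1C(=O)Cc2cc(Br)c(Br)cc21
F4 | step 9 | 2,5,6-tribromo-1-methyl-1H-indole-3-carbaldehyde | Cn1c(Br)c(C=O)c2cc(Br)c(Br)cc21
F5 | step 5 | 3,5,6-tribromo-1-[(4-methylphenyl)sulfonyl]indoline (racemic) | Cc1ccc(cc1)S(=O)(=O)N1CC(Br)c2cc(Br)c(Br)cc21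
F6 | step 5 | 5,6-dibromo-1-[(4-methylphenyl)sulfonyl]-1H-indole | Cc1ccc(cc1)S(=O)(=O)n1ccc2cc(Br)c(Br)cc21
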